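**Plan**

- Tetralin numbering is used throughout: C1 bears the pendant aryl ring, C2 and C3 the CH2OH groups, C4 is the ring CH2; the target is 1R,2S,3S, all-trans. The retrosynthesis first puts back three helpers: the two CH2OH groups become a trans-fused γ-lactone menthyl acetal, C4 a spiro-1,3-dithiane, the phenols benzyl ethers.
- The C8a–C1 bond of ring B is then cut. C1 carries the 4-oxygenated 3,5-dimethoxyphenyl ring, whose para oxygen stabilises a cation at C1 in quinone-methide fashion, and C8a of ring A lies para to the 6-methoxy group, so an intramolecular Friedel–Crafts closure of a benzylic carbinol is the event.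
- The open carbinol is cut at C1–C2 (aldol) and C3–C4 (conjugate addition) into three pieces: the dithiane of O-benzylvanillin, (5S)-5-(d-menthyloxy)furan-2(5H)-one and O-benzylsyringaldehyde.
- Forward: dithiane formation; a one-flask conjugate addition–aldol joins the whole carbon skeleton; acid closes ring B; LiAlH4 unmasks the diol and releases menthol; Raney Ni removes sulfur and benzyl groups.
- Stereochemistry: the acetal carbon of the butenolide sets C3 (anti addition), C3 sets C2 (anti aldol), and the trans lactone sets C1 in a stereoconvergent cyclisation that accepts both carbinol epimers.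

Key step: step 3

Assumption: (5S)-5-(d-menthyloxy)furan-2(5H)-one is taken to be a catalogue compound like its mirror image; it is otherwise one step from 5-hydroxyfuran-2(5H)-one and (+)-menthol (d-menthyl = (1S,2R,5S)-2-isopropyl-5-methylcyclohexyl).

**Route**

Step 1
Reactants: 1 4-(benzyloxy)-3-methoxybenzaldehyde (O-benzylvanillin); 2 propane-1,3-dithiol
Product: 3 2-[4-(benzyloxy)-3-methoxyphenyl]-1,3-dithiane
Conditions: BF3·OEt2 (0.2 equiv), CH2Cl2, 0 °C to rt
Reagents that add atoms: none
Why: Lewis-acid-catalysed dithioacetalisation of an aromatic aldehyde is routine, leaves the benzyl ether untouched and turns the aldehyde carbon into an acyl-anion equivalent (umpolung) that will become C4 of the tetralin; no stereocenter is formed.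

Step 2
Reactants: 3 2-[4-(benzyloxy)-3-methoxyphenyl]-1,3-dithiane; 4 (5S)-5-(d-menthyloxy)furan-2(5H)-one; 5 4-(benzyloxy)-3,5-dimethoxybenzaldehyde (O-benzylsyringaldehyde)
Product: 8 (3R,4S,5S)-3-{[4-(benzyloxy)-3,5-dimethoxyphenyl](hydroxy)methyl}-4-{2-[4-(benzyloxy)-3-methoxyphenyl]-1,3-dithian-2-yl}-5-(d-menthyloxy)dihydrofuran-2(3H)-one as both carbinol epimers, via 2-lithio-1,3-dithiane 6 (not isolated), via lithium lactone enolate 7 (not isolated)
Conditions: n-BuLi (1.05 equiv), THF, −78 to −20 °C; 4, −78 °C; 5, −78 °C; AcOH, −78 °C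
Reagents that add atoms: none
Why: Tandem Michael addition–aldol reaction in which the soft lithiated 2-aryl-dithiane 6 adds 1,4 to the butenolide anti to the menthyloxy group on the acetal carbon (setting the future C3) and enolate 7 is trapped by the aldehyde anti to the bulky new substituent (setting the future C2), while the carbinol carbon forms as a mixture that step 3 renders irrelevant.

Step 3
Reactants: 8 the epimeric aldol adducts
Product: 10 (3S,3aS,9R,9aS)-7-(benzyloxy)-9-[4-(benzyloxy)-3,5-dimethoxyphenyl]-6-methoxy-3-(d-menthyloxy)-3a,9,9a-trihydro-3H-spiro[naphtho[2,3-c]furan-4,2'-[1,3]dithian]-1-one (aryltetralin with trans-fused lactone acetal and spiro-dithiane at C4), via benzylic cation 9 (not isolated)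
Conditions: TFA (10 equiv), CH2Cl2, 0 °C to rt
Reagents that add atoms: none
Why: TFA ionises both carbinol epimers of 8 to one planar benzylic cation 9, stabilised as an O-benzyl para-quinone-methide oxocarbenium by the para oxygen of the 4-benzyloxy-3,5-dimethoxyphenyl ring, so the mixture from step 2 is funnelled stereoconvergently into one product. The closest known reaction type is the acid-mediated intramolecular Friedel–Crafts alkylation (cyclodehydration) of α-(aryl-hydroxymethyl)-β-benzyl-γ-butyrolactones to aryltetralin lactones. Ring B closes in a 6-exo-trig mode with respect to the cationic carbon, the ring being made of the attacking arene carbon, its neighbour that bears the dithiane carbon, the dithiane carbon, lactone C4, lactone C3 and the cationic carbon. The new stereocenter C1 is controlled by the trans-disubstituted lactone: in the half-chair transition state the pendant aryl group sits pseudo-equatorial and anti to the carbonyl branch on the neighbouring carbon, which gives the 1,2-trans-2,3-trans array. The step needs attack by the arene position para to the methoxy group and not by the position between the side chain and the methoxy group, which the para-donor effect and the crowding of the latter site secure; it also needs the acetal and the dithiane to survive, which the acyloxy-deactivated acetal carbon and the reversibility of sulfonium formation should allow.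

Step 4
Reactants: 10 the tetralin lactone acetal
Product: 11 [(2'S,3'S,4'R)-6'-(benzyloxy)-4'-[4-(benzyloxy)-3,5-dimethoxyphenyl]-7'-methoxy-3',4'-dihydro-2'H-spiro[1,3-dithiane-2,1'-naphthalene]-2',3'-diyl]dimethanol
Conditions: LiAlH4 (4 equiv), THF, 0 °C to reflux; then H2O, aq NaOH
Reagents that add atoms: none
Why: LiAlH4 reduction of a γ-alkoxy-γ-lactone to a 1,4-diol, in which hydride addition to the lactone carbonyl opens the ring to a hemiacetal alkoxide that expels menthoxide and the aldehyde so unmasked is reduced as well, so the temporary lactone acetal becomes the two hydroxymethyl groups without touching C1, C2 or C3.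

Step 5
Reactants: 11 the dithiane diol bis(benzyl ether)
Product: 12 (6S,7S,8R)-8-(4-hydroxy-3,5-dimethoxyphenyl)-6,7-bis(hydroxymethyl)-3-methoxy-5,6,7,8-tetrahydronaphthalen-2-ol (target; 1R,2S,3S in tetralin numbering)
Conditions: Raney Ni (W-2, excess), H2 (1 atm), EtOH, reflux
Reagents that add atoms: none
Why: Raney Ni desulfurisation (Mozingo reduction) converts the benzylic dithioketal into the C4 methylene and the same catalyst under H2 hydrogenolyses both aryl benzyl ethers, no stereocenter being involved.

**Compound list**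

1 | 4-(benzyloxy)-3-methoxybenzaldehyde | COc1cc(C=O)ccc1OCc1ccccc1 | starting material
2 | propane-1,3-dithiol | SCCCS | starting material
3 | 2-[4-(benzyloxy)-3-methoxyphenyl]-1,3-dithiane | COc1cc(C2SCCCS2)ccc1OCc1ccccc1 | intermediate
4 | (5S)-5-{[(1S,2R,5S)-2-isopropyl-5-methylcyclohexyl]oxy}furan-2(5H)-one | O=C1C=C[C@@H](O[C@H]2C[C@@H](C)CC[C@@H]2C(C)C)O1 | starting material
5 | 4-(benzyloxy)-3,5-dimethoxybenzaldehyde | COc1cc(C=O)cc(OC)c1OCc1ccccc1 | starting material
6 | 2-[4-(benzyloxy)-3-methoxyphenyl]-2-lithio-1,3-dithiane | COc1cc(C2([Li])SCCCS2)ccc1OCc1ccccc1 | intermediate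
7 | lithium enolate of (4S,5S)-4-{2-[4-(benzyloxy)-3-methoxyphenyl]-1,3-dithian-2-yl}-5-(d-menthyloxy)dihydrofuran-2(3H)-one (4,5-trans) | [Li]OC1=C[C@H](C2(c3ccc(OCc4ccccc4)c(OC)c3)SCCCS2)[C@@H](O[C@H]2C[C@@H](C)CC[C@@H]2C(C)C)O1 | intermediate
8 | (3R,4S,5S)-3-{[4-(benzyloxy)-3,5-dimethoxyphenyl](hydroxy)methyl}-4-{2-[4-(benzyloxy)-3-methoxyphenyl]-1,3-dithian-2-yl}-5-(d-menthyloxy)dihydrofuran-2(3H)-one, 3,4-trans-4,5-trans, both carbinol epimers | O=C1[C@@H](C(O)c2cc(OC)c(OCc3ccccc3)c(OC)c2)[C@H](C2(c3ccc(OCc4ccccc4)c(OC)c3)SCCCS2)[C@@H](O[C@H]2C[C@@H](C)CC[C@@H]2C(C)C)O1 | intermediate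
9 | benzylic cation from 8 (para-benzyloxy-stabilised, quinone-methide type) | O=C1[C@@H]([CH+]c2cc(OC)c(OCc3ccccc3)c(OC)c2)[C@H](C2(c3ccc(OCc4ccccc4)c(OC)c3)SCCCS2)[C@@H](O[C@H]2C[C@@H](C)CC[C@@H]2C(C)C)O1 | intermediate
10 | (3S,3aS,9R,9aS)-7-(benzyloxy)-9-[4-(benzyloxy)-3,5-dimethoxyphenyl]-6-methoxy-3-(d-menthyloxy)-3a,9,9a-trihydro-3H-spiro[naphtho[2,3-c]furan-4,2'-[1,3]dithian]-1-one | COc1cc2c(cc1OCc1ccccc1)[C@@H](c1cc(OC)c(OCc5ccccc5)c(OC)c1)[C@@H]3C(=O)O[C@H](O[C@H]5C[C@@H](C)CC[C@@H]5C(C)C)[C@H]3C24SCCCS4 | intermediate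
11 | [(2'S,3'S,4'R)-6'-(benzyloxy)-4'-[4-(benzyloxy)-3,5-dimethoxyphenyl]-7'-methoxy-3',4'-dihydro-2'H-spiro[1,3-dithiane-2,1'-naphthalene]-2',3'-diyl]dimethanol | COc1cc2c(cc1OCc1ccccc1)[C@@H](c1cc(OC)c(OCc5ccccc5)c(OC)c1)[C@H](CO)[C@@H](CO)C23SCCCS3 | intermediate
12 | (6S,7S,8R)-8-(4-hydroxy-3,5-dimethoxyphenyl)-6,7-bis(hydroxymethyl)-3-methoxy-5,6,7,8-tetrahydronaphthalen-2-ol | COc1cc2c(cc1O)[C@@H](c1cc(OC)c(O)c(OC)c1)[C@H](CO)[C@@H](CO)C2 | target

**Step count and risks**

Total step count: 5. Longest linear sequence: 5 steps (1 to 12).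

Steps most likely to fail, riskiest first:

Step 3. The cation may be captured by a dithiane sulfur (sulfonium formation followed by ring expansion or elimination), the menthyl acetal may ionise, or the hindered benzyl ether may be lost under acid with re-benzylation of the electron-rich rings. The fallback takes the sulfur out before the cation is made and sets out from 8. Acetone-deactivated Raney Ni in EtOH at rt should remove only the dithiane and give the sulfur-free hydroxy lactone F1 as both carbinol epimers. TFA in CH2Cl2 should then close ring B on this substrate to give the tetralin lactone acetal F2. LiAlH4 in THF should give the diol bis(benzyl ether) F3, and hydrogenolysis with H2 over Pd/C in EtOAc/MeOH comes back to the route at 12.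

Step 2. The hindered lithium aldolate may fragment by retro-aldol reaction, the enolate may be quenched by proton transfer before it meets the aldehyde, or 1,2-addition to the butenolide may compete. The fallback replaces the reversible lithium aldol by an irreversible Lewis-acid aldol and sets out from 3 and 4. Conjugate addition as in step 2 followed by trapping of the enolate with Me3SiCl should give the silyl ketene acetal F4. Mukaiyama aldol addition of F4 to 5 with BF3·OEt2 in CH2Cl2 at −78 °C and aqueous work-up comes back to the route at 8.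

Step 5. Hydrogenolysis of the benzyl ethers may stall on the sulfided nickel surface, or the polar tetraol may adsorb strongly on the large excess of nickel. The fallback separates the two tasks and sets out from 11. BCl3 with pentamethylbenzene as cation scavenger in CH2Cl2 at −78 °C should cleave both aryl benzyl ethers and leave the dithiane, giving the bisphenol dithiane diol F5. Raney Ni in EtOH at rt then only has to remove sulfur and comes back to the route at 12.

Further compounds
F1 | step 3 | (3R,4S,5S)-3-{[4-(benzyloxy)-3,5-dimethoxyphenyl](hydroxy)methyl}-4-[4-(benzyloxy)-3-methoxybenzyl]-5-(d-menthyloxy)dihydrofuran-2(3H)-one, both carbinol epimers | O=C1[C@@H](C(O)c2cc(OC)c(OCc3ccccc3)c(OC)c2)[C@H](Cc2ccc(OCc3ccccc3)c(OC)c2)[C@@H](O[C@H]2C[C@@H](C)CC[C@@H]2C(C)C)O1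
F2 | step 3 | sulfur-free analogue of 10 with CH2 at C4: 7-(benzyloxy)-9-[4-(benzyloxy)-3,5-dimethoxyphenyl]-6-methoxy-3-(d-menthyloxy)-3a,4,9,9a-tetrahydronaphtho[2,3-c]furan-1(3H)-one, same configuration as 10 | COc1cc2c(cc1OCc1ccccc1)[C@@H](c1cc(OC)c(OCc5ccccc5)c(OC)c1)[C@@H]3C(=O)O[C@H](O[C@H]5C[C@@H](C)CC[C@@H]5C(C)C)[C@H]3C2
F3 | step 3 | [(1R,2S,3S)-7-(benzyloxy)-1-[4-(benzyloxy)-3,5-dimethoxyphenyl]-6-methoxy-1,2,3,4-tetrahydronaphthalene-2,3-diyl]dimethanol | COc1cc2c(cc1OCc1ccccc1)[C@@H](c1cc(OC)c(OCc5ccccc5)c(OC)c1)[C@H](CO)[C@@H](CO)C2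
F4 | step 2 | trimethylsilyl ketene acetal of (4S,5S)-4-{2-[4-(benzyloxy)-3-methoxyphenyl]-1,3-dithian-2-yl}-5-(d-menthyloxy)dihydrofuran-2(3H)-one | C[Si](C)(C)OC1=C[C@H](C2(c3ccc(OCc4ccccc4)c(OC)c3)SCCCS2)[C@@H](O[C@H]2C[C@@H](C)CC[C@@H]2C(C)C)O1
F5 | step 5 | (2'S,3'S,4'R)-4'-(4-hydroxy-3,5-dimethoxyphenyl)-2',3'-bis(hydroxymethyl)-7'-methoxy-3',4'-dihydro-2'H-spiro[1,3-dithiane-2,1'-naphthalen]-6'-ol | COc1cc2c(cc1O)[C@@H](c1cc(OC)c(O)c(OC)c1)[C@H](CO)[C@@H](CO)C23SCCCS3
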